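The runs are calculated for substances that don't exist; scatter was added.

Early on, L runs ahead of G. In teal, which has the same [E] charge as the asked flasks, L stands at 13.1 % and G at 0.9 % at 3.00 min, when the feed ends.

the same everywhere: Z 1 mol%
- ochre: E 17 mM (fed, over 3.0 min); D 2 mM (held); J 0.33 mM; run made earlier
- amber: E 26 mM (fed, over 3.0 min); D 2 mM (held); J 0.33 mM; run made earlier
- teal: E 12 mM (fed, over 3.0 min); D 2 mM (held); J 0.49 mM; run made earlier
- north-west: E 12 mM (fed, over 3.0 min); D 2.0 mM (held); J 0.33 mM; time 15 min
- west: E 12 mM (fed, over 3.0 min); D 2.0 mM (held); J 0.33 mM; time 20 min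
- east: E 12 mM (fed, over 3.0 min); D 2.0 mM (held); J 0.33 mM; time 30 min

- ochre (time / min: E / %, G / %, L / %): 1.50: 42.3, 2.1, 6.3; 4.00: 60.1, 11.9, 26.5; 8.00: 26.8, 31.0, 44.1; 12.0: 13.1, 39.2, 50.2
- amber (time / min: E / %, G / %, L / %): 1.00: 28.8, 0, 5.5; 2.00: 46.8, 3.9, 14.9; 5.00: 32.5, 26.3, 41.4; 12.0: 1.2, 44.0, 55.6
- teal (time / min: E / %, G / %, L / %): 3.00: 86.0, 0.9, 13.1; 6.00: 64.8, 8.8, 26.2; 10.0: 44.5, 21.8, 36.7; 12.0: 35.4, 22.9, 41.5

(standard deviation of a reading: 1 percentage point)

- at the start none of D is in solution
- percentages count the whole charge, also what has not yet gone in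

- which of these there is most of at the end, counted by the E in it, north-west (L / E / G)
- which of these there is most of at the end, counted by the E in it, west (L / E / G)
- which of these there is most of at the end, counted by the E in it, east (L / E / G)
- final amount of the leader among these, as a percentage of the E charged, in north-west
- final amount of the leader among these, as a percentage of the E charged, in west
- final amount of the leader among these, as a percentage of the E charged, in east

North-west, west and east are one flask read at different times, so you draw one curve. Ochre at 12.0 min gives L minus G as 11 percentage points. Call this difference, as a share of the charge, the lead. Past the feed, E, L and G share the charge within scatter. So L equals the reacted share plus the lead, divided by two. I hold the lead at that ochre reading, so you reckon just the small thing, the E left.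

Here is my own curve. The knee comes at 3.0 min, and I take E there from teal, 86.0 %, although teal holds 0.49 mM of J against 0.33 mM. After it I treat E as a pseudo-first-order fall. Ochre from 4.00 min to 12.0 min reads 0.190 min⁻¹. Z is a fixed share of E, so I scale this by the charge to 0.134 min⁻¹. This is rough: amber from 5.00 min to 12.0 min reads 0.471 min⁻¹, more than the 0.291 min⁻¹ such scaling gives. E and L cross where E is 37.0 %, near 9.29 min. The level L runs into is 55.5 %. E left is 17.1 %, 8.75 % and 2.28 % in north-west, west and east. So I get L at 46.9 %, 51.1 % and 54.4 %.

The forecast names L, L and L, at 48 % (44 % to 52 %), 51.5 % (47.5 % to 55 %) and 55 % (51 % to 59 %). Its picture is a split that “slowly erodes an L lead”. Its values stand a little above mine in north-west, west and east.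

The flasks give L at 49.1 % in north-west, L at 52.2 % in west and L at 54.5 % in east. Each lies inside the forecast's range.

    D ⇌ Q, rate k1*(csat - [Q]) (kL = 0.310 s⁻¹)
    E + Q + Z → Z + L (k = 29000 M⁻² s⁻¹)
    Z + J ⇌ X, settled at all times (K = 7800 M⁻¹)
    L + Z ⇌ G + Z, rate k4*[Z]*[L] forward; the back reaction follows from the equilibrium constant (K = 0.810, k = 98.0 M⁻¹ s⁻¹)

Put east's 1.87 % of E and the ochre lead into the rule, and you get 54.6 % against 54.5 %. For a flask with more E left, I read the lead from a run holding similar E. The neighbour of west charged with 3.0 mM of E still holds 56.8 % of E at 20.0 min, so E leads there. Teal at 6.00 min holds 64.8 % of E with a lead of 17 points. The rule then gives 30.1 %. The neighbour holds 31.1 % of L.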